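## Retrosynthetic overview

- The target is a 4H-pyran-4-one with OMe at C6, ethyl groups at C3 and C5, and an (S)-10-acetoxyundecyl chain at C2. Chain carbons are counted C1'–C11' from the ring, and C10' is the only stereocentre.
- Key disconnection: the C2'–C3' bond, an unfunctionalised CH2–CH2 link. C2' is insulated from ring carbon C2 by the C1' methylene, and C3' is six methylenes away from the C10' acetoxy stereocentre. Both halves are therefore unstabilised primary alkyl radicals, which allows a protecting-group-free mixed Kolbe electrolysis of a pyranonylpropanoic acid with (S)-9-acetoxydecanoic acid as the last step. The two CO2H groups serve as traceless activating groups and leave as CO2.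
- Pyranone acid: the only ring of the molecule is closed once, by enol-lactonisation of a triketide methyl ester to a 4-hydroxy-2-pyrone. Regioselective O-methylation then gives the 2-methoxy-4-pyranone, and the propanoate arm is added by lateral alkylation of the ring methyl group with tert-butyl bromoacetate.
- Acetoxy acid: Cu-catalysed opening of (S)-propylene oxide (source of C10') by oct-7-enylmagnesium bromide, then acetylation and oxidative cleavage of the terminal alkene.
- Ring order: the pyranone ring is formed in step 3; no ring is formed in the key step.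

Key step: step 10

Remark: 2 and 5 are carried as mixtures of stereoisomers and enol tautomers; their sp3 centres become sp2 ring carbons in step 3.

## Route

Step 1
Reactants: 1 methyl butanoate (two molecules)
Product: 2 methyl 2-ethyl-3-oxohexanoate (racemic)
Conditions: NaOMe (0.55 equiv), toluene, reflux with removal of MeOH; then aq. HCl, 0 °C
Reagents that add atoms: none
Why: Claisen self-condensation of an ester with two α-hydrogens is driven forward by deprotonation of the β-keto ester product and removal of methanol; the new C2 centre is racemic and is lost in step 3.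

Step 2
Reactants: 2 methyl 2-ethyl-3-oxohexanoate; 3 N-methoxy-N-methylacetamide
Product: 5 methyl 2,4-diethyl-3,5-dioxohexanoate, via dilithium bis-enolate 4 (not isolated)
Conditions: LDA (2.2 equiv), THF, −78 → 0 °C; then 3 (1.1 equiv), −78 → 0 °C; aq. NH4Cl
Reagents that add atoms: lithium diisopropylamide, [Li+].CC(C)[N-]C(C)C (lithium stays in 4 only)
Why: γ-Acylation of a β-keto ester dianion, in which the more nucleophilic C4 carbanion attacks the Weinreb amide and the chelated tetrahedral adduct prevents over-addition and keeps the acidic product from quenching unreacted dianion.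

Step 3
Reactants: 5 methyl 2,4-diethyl-3,5-dioxohexanoate
Product: 6 3,5-diethyl-4-hydroxy-6-methyl-2H-pyran-2-one
Conditions: DBU (2 equiv), toluene, 80 °C; 1 M HCl work-up
Reagents that add atoms: none
Why: Base-mediated enol-lactonisation of a β,δ-diketo ester (6-exo-trig attack of the C5 enol oxygen on the ester carbonyl, loss of methanol) is the standard closure of triketides to aromatic 4-hydroxy-2-pyrones.

Step 4
Reactants: 6 3,5-diethyl-4-hydroxy-6-methyl-2H-pyran-2-one
Product: 7 3,5-diethyl-2-methoxy-6-methyl-4H-pyran-4-one
Conditions: MeOTf (1.5 equiv), CH2Cl2, 0 °C → rt; aq. NaHCO3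
Reagents that add atoms: methyl trifluoromethanesulfonate, COS(=O)(=O)C(F)(F)F
Why: A hard methylating agent should alkylate the neutral 4-hydroxy-2-pyrone at its most basic site, the lactone carbonyl oxygen, and loss of the 4-OH proton then gives the α-methoxy-γ-pyrone (the known regioselective O-methylation of 4-hydroxy-2-pyrones with methyl sulfonates).

Step 5
Reactants: 7 3,5-diethyl-2-methoxy-6-methyl-4H-pyran-4-one; 8 tert-butyl bromoacetate
Product: 10 tert-butyl 3-(3,5-diethyl-6-methoxy-4-oxo-4H-pyran-2-yl)propanoate, via lithium dienolate 9 (not isolated)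
Conditions: LiHMDS (1.1 equiv), THF, −78 °C; then 8 (1.2 equiv), −78 → −40 °C; aq. NH4Cl
Reagents that add atoms: lithium hexamethyldisilazide, [Li+].C[Si](C)(C)[N-][Si](C)(C)C (lithium stays in 9 only)
Why: Lateral (vinylogous) deprotonation of the ring methyl group gives the extended dienolate 9, which should be alkylated at its exocyclic carbon by the reactive α-bromo ester (SN2), as in the usual side-chain elaboration of 6-alkyl-2-methoxy-4-pyranones; the ethyl CH2 groups are not vinylogously activated.

Step 6
Reactants: 10 tert-butyl 3-(3,5-diethyl-6-methoxy-4-oxo-4H-pyran-2-yl)propanoate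
Product: 11 3-(3,5-diethyl-6-methoxy-4-oxo-4H-pyran-2-yl)propanoic acid
Conditions: TFA/CH2Cl2 (1:4), 0 °C → rt
Reagents that add atoms: none
Why: Acidolysis of the tert-butyl ester (loss of isobutene) frees the acid without exposing the base-sensitive methyl vinylogous carbonate of the pyranone to hydroxide.

Step 7
Reactants: 12 8-bromooct-1-ene; 13 (S)-2-methyloxirane ((S)-propylene oxide)
Product: 15 (S)-undec-10-en-2-ol, via oct-7-enylmagnesium bromide 14 (not isolated)
Conditions: Mg, THF, rt → 40 °C; then CuI (10 mol%), 13, THF, −30 → 0 °C; aq. NH4Cl
Reagents that add atoms: magnesium, [Mg] (stays in 14 only)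
Why: Cu(I)-catalysed SN2 opening of a terminal epoxide by a primary Grignard reagent occurs at the unsubstituted carbon, so the chiral-pool stereocentre is not involved and stays (S).

Step 8
Reactants: 15 (S)-undec-10-en-2-ol
Product: 16 (S)-undec-10-en-2-yl acetate
Conditions: Ac2O, pyridine, DMAP (cat.), CH2Cl2, rt
Reagents that add atoms: acetic anhydride, CC(=O)OC(C)=O
Why: DMAP-catalysed O-acylation of a secondary alcohol proceeds with retention because the C–O bond is not broken.

Step 9
Reactants: 16 (S)-undec-10-en-2-yl acetate
Product: 17 (S)-9-acetoxydecanoic acid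
Conditions: RuCl3·xH2O (3 mol%), NaIO4 (4.1 equiv), MeCN/EtOAc/H2O, rt
Reagents that add atoms: sodium periodate, [Na+].[O-]I(=O)(=O)=O; water, O
Why: RuO4-catalysed oxidative cleavage of a terminal alkene gives the one-carbon-shorter carboxylic acid directly, and the acetate and the remote stereocentre are inert to it.

Step 10
Reactants: 11 3-(3,5-diethyl-6-methoxy-4-oxo-4H-pyran-2-yl)propanoic acid; 17 (S)-9-acetoxydecanoic acid
Product: 20 (S)-11-(3,5-diethyl-6-methoxy-4-oxo-4H-pyran-2-yl)undecan-2-yl acetate (target), via pyranonylethyl radical 18 (not isolated), via (S)-8-acetoxynonyl radical 19 (not isolated)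
Conditions: undivided cell, smooth Pt anode/Pt cathode, 11 (1 equiv), 17 (4 equiv), KOH (5 mol% of total acid), MeOH, constant current ca. 0.2 A cm−2, 20–30 °C, stopped while the electrolyte is still weakly acidic
Reagents that add atoms: none
Why: At the platinum anode under the high current density of the Kolbe regime, the carboxylates of 11 and 17 are each oxidised by one electron and lose CO2 to give the primary radicals 18 and 19 side by side in the anode layer, where radical–radical combination should form the C2'–C3' CH2–CH2 bond of 20. The closest known reaction type is the mixed (crossed) Kolbe electrolysis of two primary alkanoic acids that carry remote ester, keto or aryl groups, 3-arylpropanoic acids included. No ring is closed and no stereocentre is created; the (S)-centre of 19 lies seven carbons from the radical site, has no pathway for epimerisation and should arrive unchanged. The step needs cross- over homo-coupling and one-electron (radical) over two-electron (carbocation) oxidation: the first is secured statistically by the fourfold excess of the three-step acid 17, which should channel the limiting acid 11 mainly into 20, and the second by the structure, since both radicals are primary and unstabilised (C2' is insulated from the pyranone by C1', C3' is remote from the acetoxy oxygen). The by-products differ from 20 in the number of pyranone rings (none in the 17/17 dimer, two in the 11/11 dimer), so chromatographic separation should be simple. The weakly acidic, only partly neutralised methanol should spare the acetate from methanolysis, and the pyranone, a cross-conjugated vinylogous carbonate, should be harder to oxidise than the adsorbed carboxylates.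

## Compound list

1 | methyl butanoate | CCCC(=O)OC | starting material
2 | methyl 2-ethyl-3-oxohexanoate (racemic) | CCCC(=O)C(CC)C(=O)OC | intermediate
3 | N-methoxy-N-methylacetamide | CC(=O)N(C)OC | starting material
4 | dilithium bis-enolate (dianion) of methyl 2-ethyl-3-oxohexanoate | [Li+].[Li+].CCC=C([O-])C(CC)=C([O-])OC | intermediate (not isolated)
5 | methyl 2,4-diethyl-3,5-dioxohexanoate (mixture of diastereomers and tautomers) | COC(=O)C(CC)C(=O)C(CC)C(C)=O | intermediate
6 | 3,5-diethyl-4-hydroxy-6-methyl-2H-pyran-2-one | CCc1c(O)c(CC)c(C)oc1=O | intermediate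
7 | 3,5-diethyl-2-methoxy-6-methyl-4H-pyran-4-one | CCc1c(C)oc(OC)c(CC)c1=O | intermediate
8 | tert-butyl bromoacetate | CC(C)(C)OC(=O)CBr | starting material
9 | lithium 3,5-diethyl-2-methoxy-6-methylidene-6H-pyran-4-olate (lateral dienolate of 7) | [Li+].C=C1OC(OC)=C(CC)C([O-])=C1CC | intermediate (not isolated)
10 | tert-butyl 3-(3,5-diethyl-6-methoxy-4-oxo-4H-pyran-2-yl)propanoate | CCc1c(CCC(=O)OC(C)(C)C)oc(OC)c(CC)c1=O | intermediate
11 | 3-(3,5-diethyl-6-methoxy-4-oxo-4H-pyran-2-yl)propanoic acid | CCc1c(CCC(=O)O)oc(OC)c(CC)c1=O | intermediate
12 | 8-bromooct-1-ene | C=CCCCCCCBr | starting material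
13 | (S)-2-methyloxirane | C[C@H]1CO1 | starting material
14 | oct-7-enylmagnesium bromide | C=CCCCCCC[Mg]Br | intermediate (not isolated)
15 | (S)-undec-10-en-2-ol | C=CCCCCCCC[C@H](C)O | intermediate
16 | (S)-undec-10-en-2-yl acetate | C=CCCCCCCC[C@H](C)OC(C)=O | intermediate
17 | (S)-9-acetoxydecanoic acid | OC(=O)CCCCCCC[C@H](C)OC(C)=O | intermediate
18 | 2-(3,5-diethyl-6-methoxy-4-oxo-4H-pyran-2-yl)ethyl radical | CCc1c(C[CH2])oc(OC)c(CC)c1=O | intermediate (not isolated)
19 | (S)-8-acetoxynonyl radical | [CH2]CCCCCC[C@H](C)OC(C)=O | intermediate (not isolated)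
20 | (S)-11-(3,5-diethyl-6-methoxy-4-oxo-4H-pyran-2-yl)undecan-2-yl acetate | CCc1c(CCCCCCCCC[C@H](C)OC(C)=O)oc(OC)c(CC)c1=O | target

## Step count and risks

Total step count: 10. Longest linear sequence: 7 steps (steps 1–6, then step 10); the acetoxy acid branch is 3 steps (steps 7–9).

The three steps most likely to fail:

1. Step 10 (key step). The pyranone's enol-ether flank may be oxidised at the anode in competition with carboxylate discharge. Part of 11 may be lost to symmetrical coupling if the excess of 17 is not effective. The acetate may undergo methanolysis if the electrolyte turns basic near the end. The fallback makes a different bond (C1'–C2') by polar chemistry and sets out from 7 and 15. Silylation of 15 (TBSCl, imidazole, DMF) should give (S)-tert-butyldimethyl(undec-10-en-2-yloxy)silane F1. Ozonolysis with NaBH4 work-up should give (S)-9-[(tert-butyldimethylsilyl)oxy]decan-1-ol F2, and I2, PPh3 and imidazole should convert it into (S)-tert-butyl[(10-iododecan-2-yl)oxy]dimethylsilane F3. The dienolate 9, generated from 7 as in step 5 (LiHMDS, THF/DMPU, −78 → −20 °C), is alkylated with F3 to give 2-{(S)-10-[(tert-butyldimethylsilyl)oxy]undecyl}-3,5-diethyl-6-methoxy-4H-pyran-4-one F4. TBAF in THF should give 3,5-diethyl-2-[(S)-10-hydroxyundecyl]-6-methoxy-4H-pyran-4-one F5, and acetylation (Ac2O, pyridine, DMAP) comes back to the route at 20.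

2. Step 4. Methylation may occur at the 4-hydroxyl oxygen instead of the lactone carbonyl oxygen, giving the isomeric 4-methoxy-2-pyrone, or both isomers may form. The fallback sets out from 5 and avoids any O-alkylation: dehydrative cyclisation of the β,δ-diketo methyl ester with PPh3/CCl4 (THF or MeCN, rt → 50 °C) activates the C5 enol and lets the ester carbonyl oxygen close the ring, so the ester methoxy group is kept as the ring OMe. It comes back to the route at 7 and bypasses 6; no compound outside the list is made (F0).

3. Step 5. Proton exchange between the product and unreacted dienolate may lead to double alkylation and recovered 7, and the dienolate may attack the ester carbonyl of the electrophile. The fallback installs the propanoate arm before the ring is made and sets out from 2. Commercial 4-tert-butoxy-4-oxobutanoic acid is converted (CDI, MeNHOMe·HCl) into tert-butyl 4-[methoxy(methyl)amino]-4-oxobutanoate F6. This is used in place of 3 to acylate the dianion 4 of 2, giving 8-tert-butyl 1-methyl 2,4-diethyl-3,5-dioxooctanedioate F7. DBU in toluene should give tert-butyl 3-(3,5-diethyl-4-hydroxy-2-oxo-2H-pyran-6-yl)propanoate F8. O-methylation as in step 4, with 2,6-di-tert-butyl-4-methylpyridine added as proton scavenger to spare the tert-butyl ester, comes back to the route at 10.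

## Further compounds

F1 | step 10 | (S)-tert-butyldimethyl(undec-10-en-2-yloxy)silane | C=CCCCCCCC[C@H](C)O[Si](C)(C)C(C)(C)C
F2 | step 10 | (S)-9-[(tert-butyldimethylsilyl)oxy]decan-1-ol | OCCCCCCCC[C@H](C)O[Si](C)(C)C(C)(C)C
F3 | step 10 | (S)-tert-butyl[(10-iododecan-2-yl)oxy]dimethylsilane | ICCCCCCCC[C@H](C)O[Si](C)(C)C(C)(C)C
F4 | step 10 | 2-{(S)-10-[(tert-butyldimethylsilyl)oxy]undecyl}-3,5-diethyl-6-methoxy-4H-pyran-4-one | CCc1c(CCCCCCCCC[C@H](C)O[Si](C)(C)C(C)(C)C)oc(OC)c(CC)c1=O
F5 | step 10 | 3,5-diethyl-2-[(S)-10-hydroxyundecyl]-6-methoxy-4H-pyran-4-one | CCc1c(CCCCCCCCC[C@H](C)O)oc(OC)c(CC)c1=O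
F0 | step 4 | none | none
F6 | step 5 | tert-butyl 4-[methoxy(methyl)amino]-4-oxobutanoate | CON(C)C(=O)CCC(=O)OC(C)(C)C
F7 | step 5 | 8-tert-butyl 1-methyl 2,4-diethyl-3,5-dioxooctanedioate | COC(=O)C(CC)C(=O)C(CC)C(=O)CCC(=O)OC(C)(C)C
F8 | step 5 | tert-butyl 3-(3,5-diethyl-4-hydroxy-2-oxo-2H-pyran-6-yl)propanoate | CCc1c(O)c(CC)c(CCC(=O)OC(C)(C)C)oc1=O
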